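## Retrosynthetic overview

1. The C7–O ester bond is cut first: linoleic acid is joined to the ring A enol carbon by a reagent-controlled acyloxylative dearomatization that creates the C7 quaternary centre.
2. Ring B (the pyran) is the only ring that is formed; its C1–O2 bond closes by loss of water from a hydroxy aldehyde in the same flask, just before the C7–O bond is made.
3. The hydroxy aldehyde comes from formylation of a symmetric resorcinol, which comes from its dimethyl ether.
4. The ring methyl group is put in by directed lithiation; the side chain and the C3 stereocentre come from an aryl Grignard opening of (R)-propylene oxide.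
5. Ring A is bought as a benzene ring (1-bromo-3,5-dimethoxybenzene) and is dearomatized last.

Assumption: the face chosen by the new reagent in step 5 cannot be known before the first run; the route is written with the (R,R)-iodoarene, and the (S,S)-mirror reagent (from the other lactate) replaces it with no other change if the 7S epimer is found.

Assumption: 9 is drawn as the open hydroxy aldehyde; any lactol or quinone methide 12 present at equilibrium enters step 5 in the same way.

Reagent for step 5, "(R,R)-ArI": (2R,2'R)-2,2'-[(2-iodo-1,3-phenylene)bis(oxy)]bis[N-(2,4,6-trimethylphenyl)propanamide], SMILES Cc1cc(C)c(NC(=O)[C@@H](C)Oc2cccc(O[C@H](C)C(=O)Nc3c(C)cc(C)cc3C)c2I)c(C)c1. It is recovered after the step.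

## Route

Step 1
Reactants: 1 1-bromo-3,5-dimethoxybenzene; 2 (R)-propylene oxide [(2R)-2-methyloxirane]
Product: 4 (2R)-1-(3,5-dimethoxyphenyl)propan-2-ol, via 3,5-dimethoxyphenylmagnesium bromide 3 (not isolated)
Conditions: Mg, THF, reflux; CuI (10 mol%), 2, −30 → 0 °C; then 1 M HCl
Reagents that add atoms: none
Why: Copper-catalysed SN2 opening of a terminal epoxide by an aryl Grignard reagent at the CH2 carbon; the C–O bond at the stereocentre is not touched, so the (R) centre of 2 becomes C3 (R) of the target unchanged.

Step 2
Reactants: 4 (2R)-1-(3,5-dimethoxyphenyl)propan-2-ol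
Product: 6 (2R)-1-(3,5-dimethoxy-4-methylphenyl)propan-2-ol, via dilithio species 5 (not isolated)
Conditions: n-BuLi (2.4 equiv), TMEDA, THF, 0 → 25 °C; MeI, −78 → −20 °C; then H2O
Reagents that add atoms: iodomethane, CI
Why: Directed ortho-metalation; after the alkoxide forms, the second n-BuLi removes the ring proton flanked by both methoxy groups, and the aryllithium is methylated by MeI far faster than the lithium alkoxide; no stereocentre is touched.

Step 3
Reactants: 6 (2R)-1-(3,5-dimethoxy-4-methylphenyl)propan-2-ol
Product: 7 5-[(2R)-2-hydroxypropyl]-2-methylbenzene-1,3-diol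
Conditions: BBr3 (4 equiv), CH2Cl2, −78 → 0 °C; then MeOH, H2O
Reagents that add atoms: none
Why: Lewis-acid cleavage of aryl methyl ethers (BBr3 demethylation); the unactivated secondary alcohol sits as a borate ester at low temperature and returns on hydrolysis, so C3 is untouched.

Step 4
Reactants: 7 5-[(2R)-2-hydroxypropyl]-2-methylbenzene-1,3-diol
Product: 9 2,4-dihydroxy-6-[(2R)-2-hydroxypropyl]-3-methylbenzaldehyde, via cyclic ethyl acetal 8 (not isolated)
Conditions: HC(OEt)3 (3 equiv), AlCl3 (3 equiv), CH2Cl2, 0 → 25 °C; then 1 M HCl, THF, 25 °C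
Reagents that add atoms: triethyl orthoformate, CCOC(OCC)OCC; water, O
Why: Gross–Rieche-type orthoformate formylation (electrophilic aromatic substitution); the two free ring positions are equivalent by symmetry, so one regioisomer forms, the side-chain alcohol captures the new carbon as a cyclic acetal (oxa-Pictet–Spengler-like, as in the classical closure of the citrinin ring system), and aqueous acid releases the aldehyde; C3 is untouched.

Step 5
Reactants: 9 2,4-dihydroxy-6-[(2R)-2-hydroxypropyl]-3-methylbenzaldehyde; 10 linoleic acid [(9Z,12Z)-octadeca-9,12-dienoic acid]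
Product: 13 (3R,7R)-3,7-dimethyl-6,8-dioxo-3,4,7,8-tetrahydro-6H-isochromen-7-yl (9Z,12Z)-octadeca-9,12-dienoate, via aryliodane bis(linoleate) 11 (not isolated), via quinone methide 12 (not isolated)
Conditions: (R,R)-ArI (1.2 equiv), AcOOH, AcOH, 25 °C, evaporate to dryness; 10 (2.5 equiv), PhCl, 40 °C, 5 mbar (AcOH removed); then 9 (pre-stirred with 4 Å MS and 10 mol% of 10, CH2Cl2, 40 °C), −40 → 0 °C
Reagents that add atoms: none
Why: Proposed new method: a chiral trivalent-iodine aryliodane carrying two linoleate ligands transfers one of them to C7 of the quinone methide 12 (the water-free, ring B-closed form of 9, a vinylogous 2-methyl-1,3-diketone enol whose only enol carbon is C7); the enol oxygen at C8 displaces one linoleate on iodine, the lactamide N–H groups hydrogen-bond to the iodine-bound carboxylate and fold the two arms into a C2-symmetric pocket, and the remaining linoleate is delivered to one face of C7 by ligand coupling with reductive loss of ArI, forming the C7–O bond and the 7R quaternary centre under reagent control (C3 is too remote to interfere), while any 9 that reacts in its open form converges by cyclodehydration; no peracid is present once 10 is added and trivalent-iodine carboxylates do not attack isolated alkenes, so the skipped diene survives; closest known reaction types are the racemic Wessely acyloxylation of phenols with Pb(OAc)4 or PhI(OAc)2 (including Pb(OAc)4 oxidation of benzopyrylium salts to 7-acetoxy azaphilones), the enantioselective intramolecular oxidative spirolactonization with lactamide iodoarenes, and the enantioselective diacetoxylation of styrenes by the same reagent class.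

## Compound list

1 | 1-bromo-3,5-dimethoxybenzene | COc1cc(Br)cc(OC)c1 | starting material
2 | (R)-propylene oxide, (2R)-2-methyloxirane | C[C@@H]1CO1 | starting material
3 | 3,5-dimethoxyphenylmagnesium bromide | COc1cc(OC)cc([Mg]Br)c1 | intermediate
4 | (2R)-1-(3,5-dimethoxyphenyl)propan-2-ol | C[C@@H](O)Cc1cc(OC)cc(OC)c1 | intermediate
5 | dilithio species: lithium (2R)-1-(4-lithio-3,5-dimethoxyphenyl)propan-2-olate | C[C@@H](O[Li])Cc1cc(OC)c([Li])c(OC)c1 | intermediate
6 | (2R)-1-(3,5-dimethoxy-4-methylphenyl)propan-2-ol | C[C@@H](O)Cc1cc(OC)c(C)c(OC)c1 | intermediate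
7 | 5-[(2R)-2-hydroxypropyl]-2-methylbenzene-1,3-diol | C[C@@H](O)Cc1cc(O)c(C)c(O)c1 | intermediate
8 | cyclic ethyl acetal: (3R)-1-ethoxy-3,7-dimethyl-3,4-dihydro-1H-isochromene-6,8-diol (both C1 epimers) | CCOC1O[C@H](C)Cc2cc(O)c(C)c(O)c12 | intermediate
9 | 2,4-dihydroxy-6-[(2R)-2-hydroxypropyl]-3-methylbenzaldehyde | C[C@@H](O)Cc1cc(O)c(C)c(O)c1C=O | intermediate
10 | linoleic acid, (9Z,12Z)-octadeca-9,12-dienoic acid | CCCCC/C=C\C/C=C\CCCCCCCC(=O)O | starting material
11 | aryliodane bis(linoleate): the (R,R)-iodoarene with two linoleate ligands on trivalent iodine | Cc1cc(C)c(NC(=O)[C@@H](C)Oc2cccc(O[C@H](C)C(=O)Nc3c(C)cc(C)cc3C)c2I(OC(=O)CCCCCCC/C=C\C/C=C\CCCCC)OC(=O)CCCCCCC/C=C\C/C=C\CCCCC)c(C)c1 | intermediate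
12 | quinone methide: (3R)-8-hydroxy-3,7-dimethyl-3,4-dihydro-6H-isochromen-6-one | C[C@@H]1CC2=CC(=O)C(C)=C(O)C2=CO1 | intermediate
13 | (3R,7R)-3,7-dimethyl-6,8-dioxo-3,4,7,8-tetrahydro-6H-isochromen-7-yl (9Z,12Z)-octadeca-9,12-dienoate | CCCCC/C=C\C/C=C\CCCCCCCC(=O)O[C@]1(C)C(=O)C=C2C[C@@H](C)OC=C2C1=O | target

## Step count and risks

Total step count: 5. Longest linear sequence: 5 steps (1 → 4 → 6 → 7 → 9 → 13); linoleic acid and (R)-propylene oxide are used as bought.

The three steps most likely to fail:

**Step 5 (the proposed new acyloxylation).** Ligand transfer may be slow, unselective at C7, or may give the 7-hydroxy compound through traces of water. The fallback uses known chemistry, sets out from 9 and comes back at 13. Compound 9 is closed to 12 with TFA in ClCH2CH2Cl and hydroxylated at C7 with IBX (a pentavalent-iodine reagent) and catalytic Bu4NI, the established hydroxylative dearomatization for azaphilone cores. Without facial control this gives the tertiary alcohol (3R,7R)-7-hydroxy-3,7-dimethyl-3,4-dihydro-6H-isochromene-6,8(7H)-dione F1 together with its C7 epimer (3R,7S)-7-hydroxy-3,7-dimethyl-3,4-dihydro-6H-isochromene-6,8(7H)-dione F2. These are diastereomers and are separated by chromatography. F1 is then acylated with linoleoyl chloride F3 (from 10 with (COCl)2 and catalytic DMF) using DMAP and Et3N in CH2Cl2 to give 13.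

**Step 3 (BBr3 demethylation beside a free secondary alcohol).** The alcohol may be converted to the bromide, or the cleavage may stop at the monomethyl ether. The fallback sets out from 6 and comes back at 7. The alcohol is first masked with Ac2O and pyridine as (2R)-1-(3,5-dimethoxy-4-methylphenyl)propan-2-yl acetate F4. Both methyl ethers are then cleaved with BBr3 at −78 → 0 °C to give (2R)-1-(3,5-dihydroxy-4-methylphenyl)propan-2-yl acetate F5. The acetate is removed with K2CO3 in MeOH to give 7.

**Step 2 (dianion lithiation and methylation).** The alkoxide may give poor solubility, partial O-methylation or incomplete ring lithiation. The fallback sets out from 2 and comes back at 6; the ring methyl group is bought instead of installed. Commercial 2,6-dimethoxytoluene is borylated at its least hindered C–H position with B2pin2, [Ir(cod)(OMe)]2 and 4,4'-di-tert-butyl-2,2'-bipyridine to give 2-(3,5-dimethoxy-4-methylphenyl)-4,4,5,5-tetramethyl-1,3,2-dioxaborolane F6. In the same pot CuBr2 in MeOH/H2O converts this to 5-bromo-1,3-dimethoxy-2-methylbenzene F7. Its Grignard reagent (3,5-dimethoxy-4-methylphenyl)magnesium bromide F8 (Mg, THF) opens epoxide 2 under CuI catalysis, exactly as in step 1, to give 6 directly.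

## Further compounds

F1 | step 5 | (3R,7R)-7-hydroxy-3,7-dimethyl-3,4-dihydro-6H-isochromene-6,8(7H)-dione | O[C@]1(C)C(=O)C=C2C[C@@H](C)OC=C2C1=O
F2 | step 5 | (3R,7S)-7-hydroxy-3,7-dimethyl-3,4-dihydro-6H-isochromene-6,8(7H)-dione | O[C@@]1(C)C(=O)C=C2C[C@@H](C)OC=C2C1=O
F3 | step 5 | linoleoyl chloride, (9Z,12Z)-octadeca-9,12-dienoyl chloride | CCCCC/C=C\C/C=C\CCCCCCCC(Cl)=O
F4 | step 3 | (2R)-1-(3,5-dimethoxy-4-methylphenyl)propan-2-yl acetate | CC(=O)O[C@H](C)Cc1cc(OC)c(C)c(OC)c1
F5 | step 3 | (2R)-1-(3,5-dihydroxy-4-methylphenyl)propan-2-yl acetate | CC(=O)O[C@H](C)Cc1cc(O)c(C)c(O)c1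
F6 | step 2 | 2-(3,5-dimethoxy-4-methylphenyl)-4,4,5,5-tetramethyl-1,3,2-dioxaborolane | COc1cc(B2OC(C)(C)C(C)(C)O2)cc(OC)c1C
F7 | step 2 | 5-bromo-1,3-dimethoxy-2-methylbenzene | COc1cc(Br)cc(OC)c1C
F8 | step 2 | (3,5-dimethoxy-4-methylphenyl)magnesium bromide | COc1cc([Mg]Br)cc(OC)c1C
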